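The 1,2-dioxane is cut into three pieces: dioxygen, a masked propanal unit (C3–C4) and the isopropenyl end of an acyclic triene (C5=C6). The route rests on the fact that ring carbon C5 is a bare CH2 and C6 a fully substituted, oxygen-bearing carbon, that is, the two ends of a 1,1-disubstituted alkene. In one operation a manganese-mediated aerobic radical annulation joins C4 to C5, places the peroxide oxygen on C6 and lets the ring close as a peroxy hemiacetal. Its precursors are the triene, built by two chirality-transferring Claisen rearrangements, and tert-butyl 2-formylpropanoate, whose ester is a temporary activating group lost by decarboxylation; the acetic acid arm is then added through a peroxycarbenium ion.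

Key step: step 8

Remark: ring numbering is O1–O2–C3(CH2CO2H)–C4(CH3)–C5H2–C6(CH3)(side chain). The annulation has no handle to tell methyl from the chain at C6 or to fix C4, so the route plans a chromatographic separation in step 10 instead of claiming control there.

Step 1
Reactants: 1 benzaldehyde
Product: 2 (R,E)-1-phenylbut-2-en-1-ol
Conditions: propyne, Cy2BH, toluene, 0 °C to rt; Me2Zn, −78 °C; (+)-DAIB (3-exo-dimethylaminoisoborneol, 2 mol %), then 1, −20 to 0 °C; aq NH4Cl
Reagents that add atoms: propyne (CC#C)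
Why: catalytic asymmetric alkenylzinc addition to an aldehyde, in which syn-hydroboration fixes the (E)-propenyl group, boron-to-zinc exchange gives the alkenylzinc, and the amino alcohol ligand (mirror image of the one that gives (S)-carbinols from benzaldehyde) sets the (R)-carbinol.

Step 2
Reactants: 2 (R,E)-1-phenylbut-2-en-1-ol
Product: 4 (S,E)-N,N,3-trimethyl-5-phenylpent-4-enamide, via ketene aminal 3 (not isolated)
Conditions: MeC(OMe)2NMe2 (4 equiv), xylenes, 140 °C, MeOH distilled off
Reagents that add atoms: N,N-dimethylacetamide dimethyl acetal (CC(OC)(OC)N(C)C)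
Why: Eschenmoser–Claisen rearrangement under neutral conditions, whose chair transition state with phenyl pseudo-equatorial transfers the (R)-carbinol chirality to the new (S)-methyl-bearing carbon and gives the (E)-styrene.

Step 3
Reactants: 4 (S,E)-N,N,3-trimethyl-5-phenylpent-4-enamide
Product: 5 (2E,6S,7E)-6-methyl-8-phenylocta-2,7-dien-4-one
Conditions: (E)-1-bromoprop-1-ene, t-BuLi (2 equiv), Et2O, −78 °C; then 4, THF, −78 to −20 °C; inverse quench into cold 1 M HCl
Reagents that add atoms: (E)-1-bromoprop-1-ene (C/C=C/Br)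
Why: acyl substitution of a tertiary amide by an alkenyllithium, where bromine–lithium exchange keeps the E geometry, the tetrahedral adduct prevents over-addition, and the acid quench keeps dimethylamine from adding to the enone.

Step 4
Reactants: 5 (2E,6S,7E)-6-methyl-8-phenylocta-2,7-dien-4-one
Product: 6 (2E,4R,6S,7E)-6-methyl-8-phenylocta-2,7-dien-4-ol
Conditions: (S)-Me-CBS oxazaborolidine (0.2 equiv), catecholborane, toluene, −78 °C
Reagents that add atoms: none
Why: Corey–Bakshi–Shibata reduction with 1,2-selectivity, in which the alkenyl group acts as the large substituent so that the (S)-catalyst gives the (R)-allylic alcohol under reagent control.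

Step 5
Reactants: 6 (2E,4R,6S,7E)-6-methyl-8-phenylocta-2,7-dien-4-ol
Product: 8 (4R,5E,8S,9E)-4,8-dimethyl-10-phenyldeca-5,9-dien-2-one, via allyl isopropenyl ether 7 (not isolated)
Conditions: 2-methoxypropene (6 equiv), PPTS (cat.), xylenes, sealed tube, 130 °C
Reagents that add atoms: 2-methoxypropene (C=C(C)OC)
Why: Saucy–Marbet variant of the Claisen rearrangement, in which acid-catalysed enol ether exchange gives 7 and its chair transition state (chain pseudo-equatorial) turns the (R)-carbinol into the (R)-methyl center and a new (E)-alkene.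

Step 6
Reactants: 8 (4R,5E,8S,9E)-4,8-dimethyl-10-phenyldeca-5,9-dien-2-one
Product: 9 [(1E,3S,5E,7R)-3,7,9-trimethyldeca-1,5,9-trien-1-yl]benzene
Conditions: Ph3PCH3Br, KOt-Bu, THF, 0 °C to rt
Reagents that add atoms: methyltriphenylphosphonium bromide (C[P+](c1ccccc1)(c1ccccc1)c1ccccc1.[Br-])
Why: Wittig methylenation of a methyl ketone whose stereocenter is beta to the carbonyl and so cannot epimerise.

Step 7
Reactants: 10 tert-butyl propanoate
Product: 11 tert-butyl 2-methyl-3-oxopropanoate (racemic, keto–enol mixture)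
Conditions: LiN(i-Pr)2 (2.1 equiv), THF, −78 °C; HCO2Et, −78 to 0 °C; cold aq HCl
Reagents that add atoms: ethyl formate (CCOC=O)
Why: crossed Claisen condensation (formylation) of the ester enolate, driven by deprotonation of the beta-formyl ester formed.

Step 8
Reactants: 9 [(1E,3S,5E,7R)-3,7,9-trimethyldeca-1,5,9-trien-1-yl]benzene; 11 tert-butyl 2-methyl-3-oxopropanoate
Product: 13 tert-butyl 6-[(2R,3E,6S,7E)-2,6-dimethyl-8-phenylocta-3,7-dien-1-yl]-3-hydroxy-4,6-dimethyl-1,2-dioxane-4-carboxylate (mixture at C3, C4 and C6), via hydroperoxy aldehyde 12 (not isolated)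
Conditions: Mn(OAc)3·2H2O (0.3 equiv), AcOH, dry air, 23 °C, formyl ester in twofold excess
Reagents that add atoms: dioxygen (O=O)
Why: Mn(OAc)3 (trivalent manganese) oxidises the enol of 11 to an electrophilic tertiary radical at C4, which adds to the unsubstituted terminus (C5) of the isopropenyl group of 9; the tertiary C6 radical is trapped by triplet dioxygen (C6–O bond) and the peroxyl radical is reduced by divalent manganese, which returns the oxidant and gives hydroperoxide 12. The closest known reaction type is the manganese triacetate-catalysed aerobic annulation of enolisable 1,3-dicarbonyl compounds with 1,1-disubstituted alkenes to 1,2-dioxan-3-ols, here run with an alpha-formyl ester so that C3 carries hydrogen. The 1,2-dioxane closes by reversible 6-exo-trig addition of the hydroperoxide oxygen to the formyl carbon (C3). Of the new stereocenters, C3 is an equilibrating anomeric center and C4 is erased in step 9, while C6 arises from dioxygen capture on a planar radical whose faces differ only by methyl against CH2R, so no control is expected and both C6 epimers are carried on. The step needs regioselectivity (attack at CH2 to give the tertiary radical) and chemoselectivity among three alkenes, which rest on the free CH2 terminus of the 1,1-disubstituted alkene against two 1,2-disubstituted alkenes that each carry a branched allylic carbon.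

Step 9
Reactants: 13 tert-butyl 6-[(2R,3E,6S,7E)-2,6-dimethyl-8-phenylocta-3,7-dien-1-yl]-3-hydroxy-4,6-dimethyl-1,2-dioxane-4-carboxylate
Product: 15 6-[(2R,3E,6S,7E)-2,6-dimethyl-8-phenylocta-3,7-dien-1-yl]-4,6-dimethyl-1,2-dioxan-3-ol (mixture at C3, C4 and C6), via carboxylic acid 14 (not isolated)
Conditions: TFA/CH2Cl2 (1:5), 0 °C to rt; then toluene, 40 °C
Reagents that add atoms: none
Why: acidolysis of the tert-butyl ester gives acid 14, whose ring-opened beta-formyl acid tautomer decarboxylates through its enol, and protonation at C4 is not controlled so both C4 epimers result.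

Step 10
Reactants: 15 6-[(2R,3E,6S,7E)-2,6-dimethyl-8-phenylocta-3,7-dien-1-yl]-4,6-dimethyl-1,2-dioxan-3-ol
Product: 16 (4S,6R)-6-[(2R,3E,6S,7E)-2,6-dimethyl-8-phenylocta-3,7-dien-1-yl]-3-methoxy-4,6-dimethyl-1,2-dioxane (both C3 anomers)
Conditions: MeOH, PPTS (cat.), 3 Å MS, rt; then preparative HPLC (silica)
Reagents that add atoms: methanol (CO)
Why: acid-catalysed acetalisation through the peroxycarbenium ion fixes the lactol as a configurationally stable peroxy acetal, and because C4 and C6 were formed without control the (4S,6R) series is isolated here by chromatography, the side-chain stereocenters making all isomers diastereomers.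

Step 11
Reactants: 16 (4S,6R)-6-[(2R,3E,6S,7E)-2,6-dimethyl-8-phenylocta-3,7-dien-1-yl]-3-methoxy-4,6-dimethyl-1,2-dioxane
Product: 18 2-[(3S,4S,6R)-6-[(2R,3E,6S,7E)-2,6-dimethyl-8-phenylocta-3,7-dien-1-yl]-4,6-dimethyl-1,2-dioxan-3-yl]acetic acid (target), via trimethylsilyl ester 17 (not isolated)
Conditions: CH2=C(OTMS)2 (3 equiv), TMSOTf (0.2 equiv), CH2Cl2, −78 °C; pH 4 aqueous work-up
Reagents that add atoms: 1,1-bis(trimethylsilyloxy)ethene (C=C(O[Si](C)(C)C)O[Si](C)(C)C)
Why: Mukaiyama-type substitution of a 3-alkoxy-1,2-dioxane by a silyl ketene acetal through the peroxycarbenium ion, in whose half-chair (C4 methyl and C6 chain pseudo-equatorial) axial attack at C3 should place the acetic acid arm cis to the C4 methyl, i.e. (3S), the silyl ester 17 being hydrolysed on work-up.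

Compound list
1 | benzaldehyde | O=Cc1ccccc1 | starting material
2 | (R,E)-1-phenylbut-2-en-1-ol | C/C=C/[C@@H](O)c1ccccc1 | intermediate
3 | N,N-dimethyl-1-{[(1R,2E)-1-phenylbut-2-en-1-yl]oxy}ethen-1-amine (ketene aminal) | C=C(N(C)C)O[C@H](/C=C/C)c1ccccc1 | intermediate
4 | (S,E)-N,N,3-trimethyl-5-phenylpent-4-enamide | C[C@H](/C=C/c1ccccc1)CC(=O)N(C)C | intermediate
5 | (2E,6S,7E)-6-methyl-8-phenylocta-2,7-dien-4-one | C/C=C/C(=O)C[C@H](C)/C=C/c1ccccc1 | intermediate
6 | (2E,4R,6S,7E)-6-methyl-8-phenylocta-2,7-dien-4-ol | C/C=C/[C@H](O)C[C@H](C)/C=C/c1ccccc1 | intermediate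
7 | [(1E,3S,5R,6E)-3-methyl-5-(prop-1-en-2-yloxy)octa-1,6-dien-1-yl]benzene (allyl isopropenyl ether) | C=C(C)O[C@@H](/C=C/C)C[C@H](C)/C=C/c1ccccc1 | intermediate
8 | (4R,5E,8S,9E)-4,8-dimethyl-10-phenyldeca-5,9-dien-2-one | C[C@H](/C=C/c1ccccc1)C/C=C/[C@H](C)CC(C)=O | intermediate
9 | [(1E,3S,5E,7R)-3,7,9-trimethyldeca-1,5,9-trien-1-yl]benzene | C[C@H](/C=C/c1ccccc1)C/C=C/[C@H](C)CC(C)=C | intermediate
10 | tert-butyl propanoate | CCC(=O)OC(C)(C)C | starting material
11 | tert-butyl 2-methyl-3-oxopropanoate | CC(C=O)C(=O)OC(C)(C)C | intermediate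
12 | tert-butyl (6R,7E,10S,11E)-2-formyl-4-hydroperoxy-2,4,6,10-tetramethyl-12-phenyldodeca-7,11-dienoate (C2, C4 unassigned) | C[C@H](/C=C/c1ccccc1)C/C=C/[C@H](C)CC(C)(OO)CC(C)(C=O)C(=O)OC(C)(C)C | intermediate
13 | tert-butyl 6-[(2R,3E,6S,7E)-2,6-dimethyl-8-phenylocta-3,7-dien-1-yl]-3-hydroxy-4,6-dimethyl-1,2-dioxane-4-carboxylate (mixture at C3, C4, C6) | C[C@H](/C=C/c1ccccc1)C/C=C/[C@H](C)CC1(C)CC(C)(C(=O)OC(C)(C)C)C(O)OO1 | intermediate
14 | 6-[(2R,3E,6S,7E)-2,6-dimethyl-8-phenylocta-3,7-dien-1-yl]-3-hydroxy-4,6-dimethyl-1,2-dioxane-4-carboxylic acid (mixture at C3, C4, C6) | C[C@H](/C=C/c1ccccc1)C/C=C/[C@H](C)CC1(C)CC(C)(C(=O)O)C(O)OO1 | intermediate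
15 | 6-[(2R,3E,6S,7E)-2,6-dimethyl-8-phenylocta-3,7-dien-1-yl]-4,6-dimethyl-1,2-dioxan-3-ol (mixture at C3, C4, C6) | C[C@H](/C=C/c1ccccc1)C/C=C/[C@H](C)CC1(C)CC(C)C(O)OO1 | intermediate
16 | (4S,6R)-6-[(2R,3E,6S,7E)-2,6-dimethyl-8-phenylocta-3,7-dien-1-yl]-3-methoxy-4,6-dimethyl-1,2-dioxane (both C3 anomers) | C[C@H](/C=C/c1ccccc1)C/C=C/[C@H](C)C[C@]1(C)C[C@H](C)C(OC)OO1 | intermediate
17 | trimethylsilyl 2-[(3S,4S,6R)-6-[(2R,3E,6S,7E)-2,6-dimethyl-8-phenylocta-3,7-dien-1-yl]-4,6-dimethyl-1,2-dioxan-3-yl]acetate | C[C@H](/C=C/c1ccccc1)C/C=C/[C@H](C)C[C@]1(C)C[C@H](C)[C@H](CC(=O)O[Si](C)(C)C)OO1 | intermediate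
18 | 2-[(3S,4S,6R)-6-[(2R,3E,6S,7E)-2,6-dimethyl-8-phenylocta-3,7-dien-1-yl]-4,6-dimethyl-1,2-dioxan-3-yl]acetic acid | C[C@H](/C=C/c1ccccc1)C/C=C/[C@H](C)C[C@]1(C)C[C@H](C)[C@H](CC(=O)O)OO1 | target

Total step count: 11. Longest linear sequence: 10 steps (steps 1–6 and 8–11).

Steps most likely to fail

Step 8. The aerobic manganese cycle may be diverted by autoxidation of the formyl group and of allylic C–H bonds, by cyclisation of the peroxyl radical onto the neighbouring alkene, or by radical addition to the styrenyl alkene. The fallback separates carbon–carbon from carbon–oxygen bond formation; it sets out from 11 and 9 and comes back at 13. Compound 11 is brominated (NBS, CH2Cl2, 0 °C) to tert-butyl 2-bromo-2-methyl-3-oxopropanoate F1. An oxygen-free bromine atom-transfer radical addition of F1 to 9 (Et3B, trace air, CH2Cl2, rt) should give the tertiary bromide tert-butyl (6R,7E,10S,11E)-4-bromo-2-formyl-2,4,6,10-tetramethyl-12-phenyldodeca-7,11-dienoate F2. Silver-assisted perhydrolysis of the tertiary bromide (anhydrous H2O2 in Et2O, AgOCOCF3, 0 °C) then gives hydroperoxide 12, which closes to 13.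

Step 11. Attack on the peroxycarbenium ion may occur with poor facial selectivity (arm trans to the C4 methyl), or the Lewis acid may trigger heterolysis of the O–O or C6–O bond. The fallback forms the C3–C bond before the ring; it sets out from 15 and comes back at 18. Wittig olefination of the ring-opened aldehyde form of 15 (Ph3P=CHCO2Me, CH2Cl2, rt) should give methyl (2E,8R,9E,12S,13E)-6-hydroperoxy-4,6,8,12-tetramethyl-14-phenyltetradeca-2,9,13-trienoate F3. Base-mediated 6-exo peroxy-Michael addition (Et2NH cat., CF3CH2OH, rt) closes the dioxane. HPLC then isolates methyl 2-[(3S,4S,6R)-6-[(2R,3E,6S,7E)-2,6-dimethyl-8-phenylocta-3,7-dien-1-yl]-4,6-dimethyl-1,2-dioxan-3-yl]acetate F4; the closure is reversible, so 3,4-trans material can be resubmitted. Hydrolysis (LiOH, THF/H2O, 0 °C) gives 18.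

Step 9. While the ester is cleaved, the acid may ionise the tertiary C6–O bond or add to the styrene, and decarboxylation may stall if the lactol stays closed. The fallback removes the activating group under neutral conditions; it sets out from 9 and comes back at 15. The annulation of step 8 is run with commercial ethyl 2-methyl-3-oxopropanoate to give ethyl 6-[(2R,3E,6S,7E)-2,6-dimethyl-8-phenylocta-3,7-dien-1-yl]-3-hydroxy-4,6-dimethyl-1,2-dioxane-4-carboxylate F5. Hydrolysis of F5 by pig liver esterase (a carboxylesterase; pH 7.5 phosphate buffer, acetone cosolvent, 25 °C) gives acid 14, which decarboxylates at 40 °C to 15.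

Further compounds
F1 | step 8 | tert-butyl 2-bromo-2-methyl-3-oxopropanoate | CC(Br)(C=O)C(=O)OC(C)(C)C
F2 | step 8 | tert-butyl (6R,7E,10S,11E)-4-bromo-2-formyl-2,4,6,10-tetramethyl-12-phenyldodeca-7,11-dienoate | C[C@H](/C=C/c1ccccc1)C/C=C/[C@H](C)CC(C)(Br)CC(C)(C=O)C(=O)OC(C)(C)C
F3 | step 11 | methyl (2E,8R,9E,12S,13E)-6-hydroperoxy-4,6,8,12-tetramethyl-14-phenyltetradeca-2,9,13-trienoate | C[C@H](/C=C/c1ccccc1)C/C=C/[C@H](C)CC(C)(OO)CC(C)/C=C/C(=O)OC
F4 | step 11 | methyl 2-[(3S,4S,6R)-6-[(2R,3E,6S,7E)-2,6-dimethyl-8-phenylocta-3,7-dien-1-yl]-4,6-dimethyl-1,2-dioxan-3-yl]acetate | C[C@H](/C=C/c1ccccc1)C/C=C/[C@H](C)C[C@]1(C)C[C@H](C)[C@H](CC(=O)OC)OO1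
F5 | step 9 | ethyl 6-[(2R,3E,6S,7E)-2,6-dimethyl-8-phenylocta-3,7-dien-1-yl]-3-hydroxy-4,6-dimethyl-1,2-dioxane-4-carboxylate | C[C@H](/C=C/c1ccccc1)C/C=C/[C@H](C)CC1(C)CC(C)(C(=O)OCC)C(O)OO1
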